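Per minute, the X left in the dusk flask shrinks by a fraction that I read from its last reading, 0.0406 min⁻¹, treating X as pseudo-first-order. The dawn run, with less Z, reads 0.0416 min⁻¹, about the same, so these two readings, taken at different times and each with a scatter of 1.5 percentage points, do not tell me how fast Z takes up G.

common to all: X 20 mM; G 10 µM

|  | Z | remark |
|---|---|---|
| dusk | 41 µM | the very flask that is asked about, followed so far |
| dawn | 27 µM | run made earlier |
| flask | 41 µM |  |

- dusk (time / min: E / %): 0.333: 4; 0.500: 4; 0.833: 3; 1.33: 6; 2.50: 10; 4.00: 15
- dawn (time / min: E / %): 1.50: 7; 3.00: 10; 5.00: 16; 6.00: 23; 8.00: 28; 10.0: 34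

(standard deviation of a reading: 1.5 percentage points)

* factor on the rate of making E when 5.0 % of the X are converted if G is charged twice over
* factor on the rate when 5.0 % of the X are converted if G is charged at 1.0 µM instead

- steps that have been proposed: G + Z <-> L; X + G -> E + G
- no earlier run changes the charge of G; that part of a forecast is a guess

My look time, the time for the fraction of X left to fall to one minus the conversion looked at, is 1.26 min in the dusk flask. I take it to scale inversely with the charge of G, which is a guess, since no run changes that charge. The ladder then runs from 0.630 min with G doubled, through 1.26 min, to 12.6 min at 1.0 µM, all shorter than the 24.6 min lifetime of X. I guess that the binding of G falls between the last two rungs, which would leave G mostly free at the early looks and partly bound at the late one. On that guess I expect a ratio below 0.100, the ratio of the charges, and a doubling factor just above two.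

The forecast gives 2.2 and 0.085, reasoning that “Z is not depleted, so the rate falls slightly more than tenfold”.

The flask gives 2.17 and 0.0506.

    G + Z ⇌ L (K = 33000 M⁻¹, k = 49.4 M⁻¹ s⁻¹)
    X + G → E + G, rate k2*[X]*[G]/(1 + ([X]/Km2) + ([X]/Ksi2)^2) (8.36 mM, 2.07 mM, k = 6030 M⁻¹ s⁻¹)

In the flask the look falls at 1.41 min, close to my look time of 1.26 min and shorter than the 3.26 min relaxation half-life of G + Z and L at 10.0 min, and L then holds 14.6 % of the catalyst, against 53.7 % at 24.4 min. With G at 1.0 µM my estimated look time of 12.6 min is longer than that half-life of the flask charged with 10 µM, and at the same conversion of X in the run with 1.0 µM, L holds 56.8 % of the catalyst and G 43.2 %, against 85.4 % free in the flask, which with the smaller charge gives a factor of 0.0506.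

Readings and results were generated by integration for an exercise, noise included.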